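The numbers in the tables are calculated for substances that don't exist; noise was put on by code.

The teal and violet runs share one charge of substrate and differ in partner, and that pair gives the rule I would carry to the new flask.

| flask | substrate | partner | remark | time |
|---|---|---|---|---|
| teal | 17 mM | 21 mM | run made earlier |  |
| violet | 17 mM | 32 mM | run made earlier |  |
| blue | 34 mM | 42.5 mM | run made earlier |  |
| flask | 17 mM | 42.5 mM |  | 12 h |

| run | time / h | target / % | isomer of the product A / % |
|---|---|---|---|
| teal | 1.00 | 2.5 | 43.7 |
| teal | 3.00 | 3.9 | 44.1 |
| teal | 6.00 | 2.8 | 42.1 |
| teal | 8.00 | 3.2 | 43.8 |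
| teal | 12.0 | 3.6 | 44.2 |
| violet | 1.00 | 5.2 | 45.5 |
| violet | 3.00 | 5.3 | 44.4 |
| violet | 6.00 | 3.5 | 45.7 |
| violet | 8.00 | 5.4 | 45.5 |
| violet | 12.0 | 4.5 | 43.8 |
| blue | 1.00 | 3.3 | 37.0 |
| blue | 3.00 | 2.4 | 38.7 |
| blue | 6.00 | 5.6 | 37.5 |
| blue | 8.00 | 3.3 | 35.8 |
| blue | 12.0 | 4.1 | 36.6 |

(readings scatter by 1 percentage point)

- ratio of target to isomer of the product A at 25 s
- ratio of target to isomer of the product A at 12 h
- which of target and isomer of the product A there is more of at 12 h



Summed over its samples, teal gives a ratio of target to isomer of the product A of 0.0734, and violet gives 0.106. Each ratio divided by its [partner], then averaged, gives 0.00341 /mM: the plateau ratio per unit of [partner], read at [substrate] = 17 mM, which I call the partner-scaled ratio. Blue gives less per partner, so the rule holds [substrate] fixed. For the flask, where substrate is the limiting reagent (17 mM against 42.5 mM of partner), my own reckoning is 0.145 at 12 h.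

The dispute is over the early time. The forecast reaches 0.15 at 12 h by another road, with isomer of the product A ahead, and also writes 0.15 at 25 s: “It depends on unknown kinetics, so 0.15 is only a default, with a very wide range.” So its early number is the plateau value kept as a default, not a claim about the kinetics.

Mine is a guess with a number. In violet, isomer of the product A averages 45.0 %, and with target it holds about half of the charge. If all the charge that does not end as isomer of the product A passed through target first, the early ratio stands near 1.22.

    substrate ⇌ other conformer (K = 0.870, k = 0.00990 /s)
    substrate + partner → target (k = 0.0590 /M/s)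
    partner + other conformer → isomer of the product A (k = 0.270 /M/s)
    target ⇌ isomer of the product B (K = 0.830, k = 0.0300 /s)
    2 substrate → homo dimer (k = 0.170 /M/s)
    substrate + target → side product (k = 1.30 /M/s)

The flask gives 1.25 at 25 s and 0.145 at 12 h, with isomer of the product A ahead at 45.5 % against 6.59 % of target. The early ratio is far above the default, yet the two stand level at 3.43 % each after 30.2 s, not long beyond 25 s, and by 1.20 h the flask holds 6.59 % of target and 45.5 % of isomer of the product A, the amounts it ends with, so from there a ratio near the forecast's 0.15 is right. The partner-scaled ratio 0.00341 /mM gave 0.145 for this flask; at 72 mM of partner it gives 0.246, and that neighbour reads 0.228.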